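**Remark on the structures.** The descriptors derived from the target string are (2R,3R) in ring B with the C2 side chain and the C3 oxygen cis, (R) at the side-chain carbinol and (R) in the 2-methylbutanoyl group. Compounds 5 and 6 of this route carry the matching configuration, so no structure had to be corrected. Compound 3 is taken as the purchasable free acid, which saves a saponification of its triethyl ester.

## Structural features

The target is a 2,3-dihydrobenzofuran in which benzene ring A is fused through C3a–C7a to the five-membered oxygen ring B (O1, C2, C3). C2 carries a 3-oxoprop-1-en-2-yl group (Cα=CH2 with the CHO on Cα) and C3 carries an isovalerate. These two neighbouring stereocentres are (2R,3R), so Cα and the C3 oxygen lie on the same face and H2 stands anti to the acyloxy group. C5, para to O1, carries an (R)-1-acyloxyethyl group acylated by (R)-2-methylbutanoic acid; these two stereocentres face each other across the ester linkage and are too remote to be controlled by ring B. Fragile points are the enal (Michael acceptor), the benzylic C3 ester (its loss together with H2 aromatises ring B to a benzofuran under acid or base), the p-alkoxybenzylic side-chain ester (ionisation) and the enolisable α-centre of the 2-methylbutanoate. The real difficulty is the cis C2/C3 pair with absolute control next to an electrophilic acrolein, together with telling three oxygen functions apart. The route exploits the chain O(C3)–C(=O)–Cα–C2–C3 as a latent γ-lactone: the acrolein carbonyl carbon can be tied to the C3 oxygen, and the C2–H bond cis to that oxygen is an ether α-C–H bond lying 1,5 to a carbenoid placed at Cα.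

## Logic of the disconnections

**18 ⇒ 17 ⇒ 16.** The aldehyde is taken back to the primary allylic alcohol (carbinol C–H bonds restored) and its O–H to an O–Si bond. The enal is the most electrophilic group and is best unveiled last; 16 then holds only esters, an ether and an isolated alkene. The forward steps need a fluoride source that is not basic, so that the C3 ester neither migrates to the free primary hydroxyl nor is eliminated, and a neutral oxidant selective for the allylic alcohol.

**16 ⇒ 14 + 15.** The acyl C–O bond of the side-chain ester is cut. This brings in one stereocentre and five carbons as a purchasable acid. The forward acylation must not enolise the α-centre of 15 and must not ionise the benzylic carbinol of 14.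

**14 ⇒ 13.** The carbinol C–H bond is cut, leaving an aryl methyl ketone. The centre is too far from ring B for substrate control, so a ketone that a chiral catalyst can reduce is the logical precursor. The forward reduction must be catalyst-controlled and must spare the ester, the silyl ether and the 1,1-disubstituted alkene.

**13 ⇒ 12 ⇒ 11.** The C5–C(acetyl) bond is cut back to an aryl bromide, with an enol ether as the masked ketone. Bromine is present in a commercial starting material, is inert to every earlier step and deactivates ring A in the key step. The forward coupling must be neutral and must tolerate a benzylic ester, an allylic aryl ether and a silyl ether; unmasking must need only dilute acid.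

**11 ⇒ 10 ⇒ 8 + 9.** The acyl C–O bond at the C3 oxygen and the O–Si bond are cut. This reduces the problem to a diol whose hydroxyls differ in class (primary allylic, hindered secondary benzylic). The forward demand is clean primary silylation so that both operations can run in one flask.

**8 ⇒ 7.** In the retrosynthetic sense the primary carbinol carbon is raised to the acid level and joined to the C3 oxygen as a lactone (acyl C–O bond formed). The cis-fused bicycle encodes the cis C2/C3 relation in a ring fusion and removes the need to distinguish the two oxygens. The forward reduction must be exhaustive and 1,2 only.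

**7 ⇒ 6.** The Cα=CH2 bond is cut to an α-phosphono lactone and formaldehyde. The phosphonate is the group that also makes the diazo precursor stable and easy to prepare. The forward olefination must outrun β-elimination of the O1 aryloxide from the Cα carbanion.

**6 ⇒ 5.** The C2–Cα bond is cut. This removes the lactone ring and the C2 stereocentre and leaves a single stereocentre at C3, one bond from the carbon that becomes C2. The forward step must insert into the cis C2–H bond and not into C3–H, the arene or the O1 lone pair.

**5 ⇒ 4 ⇒ 2 + 3.** The C=N2 bond and then the acyl C–O bond at the C3 oxygen are cut. Both forward steps are routine; the only demand is that the benzylic C3–O bond is never ionised.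

**2 ⇒ 1.** The C3–H bond is cut, leaving a commercial aryl ketone. The forward reduction must deliver hydride to one face under catalyst control and under conditions that do not dehydrate 2.

## Other disconnections considered

**Alternative 1:** The cut is C2–C3 (with Cα–B). In the forward sense a copper boryl (monovalent copper, chiral ligand) would add across the terminal C=C of aryloxyallene aldehyde A1, and the γ-aryloxyallylcopper would attack the ortho aldehyde through its oxygen-bearing carbon to give A2.
- In its favour: ring B, both ring stereocentres and a handle at Cα arise in one step, with the complete side chain already in place. No aryl coupling and no hydroxyl protection are needed after ring formation.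
- Against it here: the cis relation and the absolute sense depend on the allylcopper geometry and on a chiral ligand, with direct boryl addition to the aldehyde as a competing path. The C–B bond must still be turned into C–CHO (homologation, oxidation, second oxidation, joining the route at 17) beside two esters. A1 requires a base-mediated propargyl-to-allenyl shift in the presence of an aldehyde and an ester.
- Comparison: on structure it is more convergent and better in redox and protecting-group economy. On mechanism the chosen plan is more secure, because cis fusion is a geometric necessity and not a selectivity. On step count the two are about equal.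

**Alternative 2:** The cuts are C3a–C7a and C4–C5, so ring A is built last. On heating, the tethered terminal alkyne of pyridazinyl ether A3 would add across C3 and C6 of the acetylpyridazine and expel N2 to give A4, which is the same compound as 13.
- In its favour: C2 and C3 come from a carbohydrate template with no asymmetric catalysis; the acetyl position is unambiguous; nitrogen loss is irreversible; no tin or palladium is used; the last four steps are shared with the chosen route.
- Against it here: A3 needs a long sequence of degradation, protecting-group changes and an SNAr by a hindered secondary alkoxide. The cycloaddition of an unactivated alkyne needs high temperature, which endangers the propargylic ester and the allyl heteroaryl ether through sigmatropic shifts.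
- Comparison: it is equal on the stereochemical security of ring B and better on the regiochemical certainty of the acetyl group. It is clearly worse on step economy.

**Alternative 3:** The cut is O1–C7a. With carbonate base in a dipolar aprotic solvent, the C2 alkoxide of syn-diol A5 would displace fluoride para to the acetyl group and give A6.
- In its favour: an asymmetric dihydroxylation sets both ring stereocentres at once, and the syn relation maps onto cis. No protecting group is needed, the acetyl group is present from the start, and the target would be about eight steps away.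
- Against it here: the dihydroxylation must choose the styrenyl double bond of an electron-poor aryl diene over the 1,1-disubstituted one. A single acetyl group is a modest SNAr activator and is enolisable under the basic conditions. The isopropenyl methyl of A6 must later be oxidised to CHO beside a tertiary allylic C2–H and an acid-labile C3 ester.
- Comparison: it is better on step economy and equal on the reliability of ring closure. The chosen plan is stronger on structure, since the aldehyde carbon arrives at the right position and oxidation level without a late C–H oxidation, and its stereocontrol does not rest on a regioselective dihydroxylation.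

Key step: step 4

## Route

Step 1
Reactants: 1 5-bromobenzofuran-3(2H)-one
Product: 2 (R)-5-bromo-2,3-dihydrobenzofuran-3-ol
Conditions: RuCl(p-cymene)[(S,S)-TsDPEN] (1 mol %), HCO2H/Et3N (5:2), CH2Cl2, rt; non-acidic work-up
Reagents that add atoms: none
Why: Noyori–Ikariya asymmetric transfer hydrogenation of an aryl ketone; the (S,S)-catalyst delivers hydride to the face that gives (S)-1-arylethanols, which is the (R)-alcohol here because the oxygen-bearing C2 outranks the aryl carbon. The buffered medium and neutral work-up avoid dehydration to the benzofuran.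

Step 2
Reactants: 2 (R)-5-bromo-2,3-dihydrobenzofuran-3-ol; 3 2-(diethoxyphosphoryl)acetic acid
Product: 4 (R)-5-bromo-2,3-dihydrobenzofuran-3-yl 2-(diethoxyphosphoryl)acetate
Conditions: EDC·HCl, DMAP (cat.), CH2Cl2, 0 °C → rt
Reagents that add atoms: none
Why: Steglich-type carbodiimide esterification; only the O–H bond of 2 reacts, so C3 keeps its configuration.

Step 3
Reactants: 4 (R)-5-bromo-2,3-dihydrobenzofuran-3-yl 2-(diethoxyphosphoryl)acetate
Product: 5 (R)-5-bromo-2,3-dihydrobenzofuran-3-yl 2-diazo-2-(diethoxyphosphoryl)acetate
Conditions: p-ABSA, DBU, MeCN, 0 °C → rt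
Reagents that add atoms: 4-acetamidobenzenesulfonyl azide (p-ABSA), CC(=O)Nc1ccc(cc1)S(=O)(=O)N=[N+]=[N-]
Why: Regitz diazo transfer to the methylene activated by ester and phosphonate; p-ABSA is chosen as the less hazardous sulfonyl azide and the product is a stabilised acceptor/acceptor diazo compound.

Step 4
Reactants: 5 (R)-5-bromo-2,3-dihydrobenzofuran-3-yl 2-diazo-2-(diethoxyphosphoryl)acetate
Product: 6 diethyl [(3aS,8bR)-7-bromo-2-oxo-2,3,3a,8b-tetrahydrofuro[3,2-b]benzofuran-3-yl]phosphonate (cis-fused lactone, mixture of epimers at the phosphonate carbon)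
Conditions: Rh2(OAc)4 (2 mol %), CH2Cl2, reflux, slow addition of 5
Reagents that add atoms: none
Why: Rh2(OAc)4 takes N2 from 5 and forms an electrophilic divalent-rhodium carbenoid at Cα, which inserts into the C2–H bond through a concerted, hydride-like three-centre transition state assisted by the O1 lone pair, forming C2–Cα and releasing the catalyst. The closest known reaction type is the dirhodium-catalysed intramolecular C–H insertion of α-diazo esters, α-phosphono diazoacetates included, into ether α-C–H bonds to give γ-lactones. The lactone ring closes by C–C bond formation in a 1,5-insertion, the five-membered ring being the kinetically preferred size, and is fused to ring B along C2–C3. The C2 stereocentre is controlled by C3: the three-atom O–C(=O)–Cα tether reaches only the hydrogen cis to the C3 oxygen, because a trans-fused bicyclo[3.3.0] junction is too strained, and the new bond takes the place of that hydrogen. The phosphonate carbon forms as epimers, which is of no consequence because step 5 removes it. Site selectivity is needed against C3–H (four-membered ring, bond deactivated by the acyloxy group), against attack on ring A at C4 (ring deactivated by bromine, C4 flanked by it) and against ylide formation at O1 (weakly basic aryl ether oxygen, reversible); slow addition suppresses carbene dimerisation. The aryl bromide and the benzylic ester are untouched under these neutral conditions.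

Step 5
Reactants: 6 diethyl [(3aS,8bR)-7-bromo-2-oxo-2,3,3a,8b-tetrahydrofuro[3,2-b]benzofuran-3-yl]phosphonate
Product: 7 (3aR,8bR)-7-bromo-3-methylidene-3a,8b-dihydrofuro[3,2-b]benzofuran-2(3H)-one
Conditions: aq. HCHO (37 %), K2CO3, THF, 0 °C → rt
Reagents that add atoms: formaldehyde, C=O
Why: Horner–Wadsworth–Emmons methylenation; both phosphonate epimers give the same carbanion, and excess formaldehyde traps it before the O1 aryloxide can be expelled from the β-carbon.

Step 6
Reactants: 7 (3aR,8bR)-7-bromo-3-methylidene-3a,8b-dihydrofuro[3,2-b]benzofuran-2(3H)-one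
Product: 8 (2R,3R)-5-bromo-2-(3-hydroxyprop-1-en-2-yl)-2,3-dihydrobenzofuran-3-ol
Conditions: i-Bu2AlH (4 equiv), CH2Cl2, −78 → 0 °C; aq. KNaC4H4O6 (potassium sodium tartrate)
Reagents that add atoms: none
Why: 1,2-reduction of the α-methylene lactone by the electrophilic aluminium hydride, first to the lactol aluminate and then, after ring opening, of the enal to the allylic alcohol; no bond at C2 or C3 is broken.

Step 7
Reactants: 8 (2R,3R)-5-bromo-2-(3-hydroxyprop-1-en-2-yl)-2,3-dihydrobenzofuran-3-ol; 9 3-methylbutanoyl chloride (isovaleryl chloride)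
Product: 11 (2R,3R)-5-bromo-2-[3-(tert-butyldimethylsilyloxy)prop-1-en-2-yl]-2,3-dihydrobenzofuran-3-yl 3-methylbutanoate, via primary silyl ether 10 (not isolated)
Conditions: TBSCl (1.05 equiv), Et3N, DMAP (cat.), CH2Cl2, 0 °C; then 9, pyridine, 0 °C → rt
Reagents that add atoms: tert-butyldimethylsilyl chloride, CC(C)(C)[Si](C)(C)Cl
Why: Silylation selects the primary allylic hydroxyl over the hindered secondary benzylic one; DMAP-catalysed acylation of the remaining C3–OH in the same flask occurs at oxygen with retention.

Step 8
Reactants: 11 (2R,3R)-5-bromo-2-[3-(tert-butyldimethylsilyloxy)prop-1-en-2-yl]-2,3-dihydrobenzofuran-3-yl 3-methylbutanoate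
Product: 13 (2R,3R)-5-acetyl-2-[3-(tert-butyldimethylsilyloxy)prop-1-en-2-yl]-2,3-dihydrobenzofuran-3-yl 3-methylbutanoate, via enol ether 12 (not isolated)
Conditions: Bu3Sn[C(OEt)=CH2], Pd(PPh3)4 (5 mol %), toluene, 90 °C; then 1 M HCl, THF, 0 °C
Reagents that add atoms: tributyl(1-ethoxyvinyl)stannane, CCCC[Sn](CCCC)(CCCC)C(=C)OCC; water, O
Why: Stille coupling (oxidative addition of zerovalent palladium into C5–Br, transmetalation, reductive elimination) under neutral conditions; the electron-rich α-aryl enol ether is hydrolysed by cold dilute acid much faster than the primary silyl ether or the benzylic ester react.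

Step 9
Reactants: 13 (2R,3R)-5-acetyl-2-[3-(tert-butyldimethylsilyloxy)prop-1-en-2-yl]-2,3-dihydrobenzofuran-3-yl 3-methylbutanoate
Product: 14 (2R,3R)-2-[3-(tert-butyldimethylsilyloxy)prop-1-en-2-yl]-5-[(R)-1-hydroxyethyl]-2,3-dihydrobenzofuran-3-yl 3-methylbutanoate
Conditions: RuCl(p-cymene)[(R,R)-TsDPEN] (2 mol %), HCO2H/Et3N (5:2), CH2Cl2, 30 °C
Reagents that add atoms: none
Why: Noyori–Ikariya transfer hydrogenation under catalyst control; the (R,R)-catalyst gives (R)-1-arylethanols, and the ruthenium hydride is selective for the ketone over ester, silyl ether and unactivated alkene.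

Step 10
Reactants: 14 (2R,3R)-2-[3-(tert-butyldimethylsilyloxy)prop-1-en-2-yl]-5-[(R)-1-hydroxyethyl]-2,3-dihydrobenzofuran-3-yl 3-methylbutanoate; 15 (R)-2-methylbutanoic acid
Product: 16 (R)-1-{(2R,3R)-2-[3-(tert-butyldimethylsilyloxy)prop-1-en-2-yl]-3-(3-methylbutanoyloxy)-2,3-dihydrobenzofuran-5-yl}ethyl (R)-2-methylbutanoate
Conditions: EDC·HCl, DMAP (cat.), CH2Cl2, 0 °C
Reagents that add atoms: none
Why: Carbodiimide/DMAP esterification at the carbinol oxygen; no bond to either stereocentre is broken, and low temperature with catalytic DMAP limits enolisation of the activated acid.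

Step 11
Reactants: 16 (R)-1-{(2R,3R)-2-[3-(tert-butyldimethylsilyloxy)prop-1-en-2-yl]-3-(3-methylbutanoyloxy)-2,3-dihydrobenzofuran-5-yl}ethyl (R)-2-methylbutanoate
Product: 17 (R)-1-[(2R,3R)-2-(3-hydroxyprop-1-en-2-yl)-3-(3-methylbutanoyloxy)-2,3-dihydrobenzofuran-5-yl]ethyl (R)-2-methylbutanoate
Conditions: HF·pyridine, pyridine, THF, 0 °C → rt
Reagents that add atoms: none
Why: Fluoride-driven Si–O cleavage of a primary silyl ether in a buffered, non-basic medium, chosen so that the C3 ester neither migrates to the liberated hydroxyl nor is eliminated.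

Step 12
Reactants: 17 (R)-1-[(2R,3R)-2-(3-hydroxyprop-1-en-2-yl)-3-(3-methylbutanoyloxy)-2,3-dihydrobenzofuran-5-yl]ethyl (R)-2-methylbutanoate
Product: 18 (R)-1-[(2R,3R)-3-(3-methylbutanoyloxy)-2-(3-oxoprop-1-en-2-yl)-2,3-dihydrobenzofuran-5-yl]ethyl (R)-2-methylbutanoate
Conditions: MnO2 (activated, excess), CH2Cl2, rt
Reagents that add atoms: none
Why: Heterogeneous MnO2 oxidation, selective for allylic alcohols and neutral, so the esters, the C2/C3 centres and the new enal are left alone.

## Compound list

1 | 5-bromobenzofuran-3(2H)-one | O=C1COc2ccc(Br)cc21 | starting material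
2 | (R)-5-bromo-2,3-dihydrobenzofuran-3-ol | O[C@H]1COc2ccc(Br)cc21 | intermediate
3 | 2-(diethoxyphosphoryl)acetic acid | CCOP(=O)(OCC)CC(=O)O | starting material
4 | (R)-5-bromo-2,3-dihydrobenzofuran-3-yl 2-(diethoxyphosphoryl)acetate | CCOP(=O)(OCC)CC(=O)O[C@H]1COc2ccc(Br)cc21 | intermediate
5 | (R)-5-bromo-2,3-dihydrobenzofuran-3-yl 2-diazo-2-(diethoxyphosphoryl)acetate | CCOP(=O)(OCC)C(=[N+]=[N-])C(=O)O[C@H]1COc2ccc(Br)cc21 | intermediate
6 | diethyl [(3aS,8bR)-7-bromo-2-oxo-2,3,3a,8b-tetrahydrofuro[3,2-b]benzofuran-3-yl]phosphonate | CCOP(=O)(OCC)C1[C@H]2Oc3ccc(Br)cc3[C@H]2OC1=O | intermediate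
7 | (3aR,8bR)-7-bromo-3-methylidene-3a,8b-dihydrofuro[3,2-b]benzofuran-2(3H)-one | C=C1[C@H]2Oc3ccc(Br)cc3[C@H]2OC1=O | intermediate
8 | (2R,3R)-5-bromo-2-(3-hydroxyprop-1-en-2-yl)-2,3-dihydrobenzofuran-3-ol | C=C(CO)[C@H]1Oc2ccc(Br)cc2[C@H]1O | intermediate
9 | 3-methylbutanoyl chloride | CC(C)CC(=O)Cl | starting material
10 | (2R,3R)-5-bromo-2-[3-(tert-butyldimethylsilyloxy)prop-1-en-2-yl]-2,3-dihydrobenzofuran-3-ol | C=C(CO[Si](C)(C)C(C)(C)C)[C@H]1Oc2ccc(Br)cc2[C@H]1O | intermediate
11 | (2R,3R)-5-bromo-2-[3-(tert-butyldimethylsilyloxy)prop-1-en-2-yl]-2,3-dihydrobenzofuran-3-yl 3-methylbutanoate | C=C(CO[Si](C)(C)C(C)(C)C)[C@H]1Oc2ccc(Br)cc2[C@H]1OC(=O)CC(C)C | intermediate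
12 | (2R,3R)-2-[3-(tert-butyldimethylsilyloxy)prop-1-en-2-yl]-5-(1-ethoxyvinyl)-2,3-dihydrobenzofuran-3-yl 3-methylbutanoate | C=C(CO[Si](C)(C)C(C)(C)C)[C@H]1Oc2ccc(C(=C)OCC)cc2[C@H]1OC(=O)CC(C)C | intermediate
13 | (2R,3R)-5-acetyl-2-[3-(tert-butyldimethylsilyloxy)prop-1-en-2-yl]-2,3-dihydrobenzofuran-3-yl 3-methylbutanoate | C=C(CO[Si](C)(C)C(C)(C)C)[C@H]1Oc2ccc(C(C)=O)cc2[C@H]1OC(=O)CC(C)C | intermediate
14 | (2R,3R)-2-[3-(tert-butyldimethylsilyloxy)prop-1-en-2-yl]-5-[(R)-1-hydroxyethyl]-2,3-dihydrobenzofuran-3-yl 3-methylbutanoate | C=C(CO[Si](C)(C)C(C)(C)C)[C@H]1Oc2ccc([C@@H](C)O)cc2[C@H]1OC(=O)CC(C)C | intermediate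
15 | (R)-2-methylbutanoic acid | OC(=O)[C@H](C)CC | starting material
16 | (R)-1-{(2R,3R)-2-[3-(tert-butyldimethylsilyloxy)prop-1-en-2-yl]-3-(3-methylbutanoyloxy)-2,3-dihydrobenzofuran-5-yl}ethyl (R)-2-methylbutanoate | C=C(CO[Si](C)(C)C(C)(C)C)[C@H]1Oc2ccc([C@@H](C)OC(=O)[C@H](C)CC)cc2[C@H]1OC(=O)CC(C)C | intermediate
17 | (R)-1-[(2R,3R)-2-(3-hydroxyprop-1-en-2-yl)-3-(3-methylbutanoyloxy)-2,3-dihydrobenzofuran-5-yl]ethyl (R)-2-methylbutanoate | C=C(CO)[C@H]1Oc2ccc([C@@H](C)OC(=O)[C@H](C)CC)cc2[C@H]1OC(=O)CC(C)C | intermediate
18 | (R)-1-[(2R,3R)-3-(3-methylbutanoyloxy)-2-(3-oxoprop-1-en-2-yl)-2,3-dihydrobenzofuran-5-yl]ethyl (R)-2-methylbutanoate | C=C(C=O)[C@H]1Oc2ccc([C@@H](C)OC(=O)[C@H](C)CC)cc2[C@H]1OC(=O)CC(C)C | target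

## Step count and least certain steps

Total step count: 12. Longest linear sequence: 12 steps (1 to 18); 3, 9 and 15 enter as purchased compounds.

**Step 4 (key step).**
- What may go wrong: diversion of the carbenoid into other channels (insertion into C3–H, attack on ring A at C4, ylide formation at O1, dimerisation), or thermal loss of the phosphonoacetate from C3 with aromatisation before insertion. The phosphoryl-stabilised carbenoid is sluggish, which lengthens its exposure to these paths.
- Fallback, setting out from 1 and coming back at 7, without carbenoid chemistry: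
  - Knoevenagel-type condensation of 1 with ethyl glyoxylate would give ethyl (Z)-(5-bromo-3-oxobenzofuran-2(3H)-ylidene)acetate F1.
  - Conjugate reduction of the doubly activated C=C with Hantzsch ester would give ethyl (5-bromo-3-oxo-2,3-dihydrobenzofuran-2-yl)acetate F2, whose C2 epimerises freely.
  - Transfer hydrogenation with the catalyst of step 1 under dynamic kinetic resolution should reduce the ketone to the (R)-alcohol cis to the C2 substituent, and lactonisation would give (3aR,8bR)-7-bromo-3a,8b-dihydrofuro[3,2-b]benzofuran-2(3H)-one F3.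
  - Carboxylation with MeOMgOCO2Me in DMF would give (3aR,8bR)-7-bromo-2-oxo-2,3,3a,8b-tetrahydrofuro[3,2-b]benzofuran-3-carboxylic acid F4, and decarboxylative Mannich methylenation (aq. HCHO, Et2NH, NaOAc/AcOH) would return to 7.

**Step 6.**
- What may go wrong: conjugate hydride delivery to the α-methylene lactone, after which the resulting enolate can expel the O1 aryloxide and open ring B; or incomplete reduction that stops at the lactol.
- Fallback, setting out from 7 and coming back at 8, masking the alkene during reduction:
  - Conjugate addition of PhSeH (from PhSeSePh and NaBH4 in EtOH) would give (3aR,8bR)-7-bromo-3-[(phenylselanyl)methyl]-3a,8b-dihydrofuro[3,2-b]benzofuran-2(3H)-one F5.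
  - LiAlH4 (THF, 0 °C) would reduce it to (2R,3R)-5-bromo-2-[1-hydroxy-3-(phenylselanyl)propan-2-yl]-2,3-dihydrobenzofuran-3-ol F6.
  - Oxidation with H2O2 and syn-elimination of the selenoxide toward the only β-hydrogen would regenerate the 1,1-disubstituted alkene of 8.

**Step 8.**
- What may go wrong: ionisation of the allylic C2–O1 aryl ether by zerovalent palladium (epimerisation at C2 or ring opening), slow oxidative addition into the electron-rich C5–Br bond at a temperature where the C3 ester begins to eliminate, or loss of the silyl group during hydrolysis.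
- Fallback, setting out from 6 and coming back at 12, moving the coupling to a substrate without an allylic ether:
  - The same Stille coupling on 6, without acid work-up, would give diethyl [(3aS,8bR)-7-(1-ethoxyvinyl)-2-oxo-2,3,3a,8b-tetrahydrofuro[3,2-b]benzofuran-3-yl]phosphonate F7.
  - Methylenation as in step 5 would give (3aR,8bR)-7-(1-ethoxyvinyl)-3-methylidene-3a,8b-dihydrofuro[3,2-b]benzofuran-2(3H)-one F8.
  - Reduction as in step 6 would give (2R,3R)-5-(1-ethoxyvinyl)-2-(3-hydroxyprop-1-en-2-yl)-2,3-dihydrobenzofuran-3-ol F9.
  - Silylation would give (2R,3R)-2-[3-(tert-butyldimethylsilyloxy)prop-1-en-2-yl]-5-(1-ethoxyvinyl)-2,3-dihydrobenzofuran-3-ol F10, and acylation with 9 would give 12, which is hydrolysed to 13 as in step 8.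
  - All intermediates would be handled on base-washed silica because the enol ether is acid-labile.

**Step 10.**
- What may go wrong: partial epimerisation of the α-centre of 15 through enolisation of the activated acyl species, or erosion at the p-alkoxybenzylic carbinol by ionisation. Either would give diastereomers that are hard to separate.
- Fallback, setting out from 13 and coming back at 16, activating the alcohol and not the acid:
  - Reduction of 13 with RuCl(p-cymene)[(S,S)-TsDPEN] would give (2R,3R)-2-[3-(tert-butyldimethylsilyloxy)prop-1-en-2-yl]-5-[(S)-1-hydroxyethyl]-2,3-dihydrobenzofuran-3-yl 3-methylbutanoate F11.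
  - Mitsunobu esterification with 15 (PPh3, DIAD, toluene, −20 °C) would form the C–O bond with inversion and give 16, with the acid never activated.

## Further compounds

F1 | step 4 | ethyl (Z)-(5-bromo-3-oxobenzofuran-2(3H)-ylidene)acetate | CCOC(=O)/C=C1\Oc2ccc(Br)cc2C1=O
F2 | step 4 | ethyl (5-bromo-3-oxo-2,3-dihydrobenzofuran-2-yl)acetate | CCOC(=O)CC1Oc2ccc(Br)cc2C1=O
F3 | step 4 | (3aR,8bR)-7-bromo-3a,8b-dihydrofuro[3,2-b]benzofuran-2(3H)-one | O=C1C[C@H]2Oc3ccc(Br)cc3[C@H]2O1
F4 | step 4 | (3aR,8bR)-7-bromo-2-oxo-2,3,3a,8b-tetrahydrofuro[3,2-b]benzofuran-3-carboxylic acid | OC(=O)C1[C@H]2Oc3ccc(Br)cc3[C@H]2OC1=O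
F5 | step 6 | (3aR,8bR)-7-bromo-3-[(phenylselanyl)methyl]-3a,8b-dihydrofuro[3,2-b]benzofuran-2(3H)-one | c1ccccc1[Se]CC1[C@H]2Oc3ccc(Br)cc3[C@H]2OC1=O
F6 | step 6 | (2R,3R)-5-bromo-2-[1-hydroxy-3-(phenylselanyl)propan-2-yl]-2,3-dihydrobenzofuran-3-ol | OCC(C[Se]c1ccccc1)[C@H]1Oc2ccc(Br)cc2[C@H]1O
F7 | step 8 | diethyl [(3aS,8bR)-7-(1-ethoxyvinyl)-2-oxo-2,3,3a,8b-tetrahydrofuro[3,2-b]benzofuran-3-yl]phosphonate | CCOP(=O)(OCC)C1[C@H]2Oc3ccc(C(=C)OCC)cc3[C@H]2OC1=O
F8 | step 8 | (3aR,8bR)-7-(1-ethoxyvinyl)-3-methylidene-3a,8b-dihydrofuro[3,2-b]benzofuran-2(3H)-one | C=C1[C@H]2Oc3ccc(C(=C)OCC)cc3[C@H]2OC1=O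
F9 | step 8 | (2R,3R)-5-(1-ethoxyvinyl)-2-(3-hydroxyprop-1-en-2-yl)-2,3-dihydrobenzofuran-3-ol | C=C(CO)[C@H]1Oc2ccc(C(=C)OCC)cc2[C@H]1O
F10 | step 8 | (2R,3R)-2-[3-(tert-butyldimethylsilyloxy)prop-1-en-2-yl]-5-(1-ethoxyvinyl)-2,3-dihydrobenzofuran-3-ol | C=C(CO[Si](C)(C)C(C)(C)C)[C@H]1Oc2ccc(C(=C)OCC)cc2[C@H]1O
F11 | step 10 | (2R,3R)-2-[3-(tert-butyldimethylsilyloxy)prop-1-en-2-yl]-5-[(S)-1-hydroxyethyl]-2,3-dihydrobenzofuran-3-yl 3-methylbutanoate | C=C(CO[Si](C)(C)C(C)(C)C)[C@H]1Oc2ccc([C@H](C)O)cc2[C@H]1OC(=O)CC(C)C
A1 | alternative 1 | (R)-1-[3-formyl-4-(propa-1,2-dien-1-yloxy)phenyl]ethyl (R)-2-methylbutanoate | C=C=COc1ccc([C@@H](C)OC(=O)[C@H](C)CC)cc1C=O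
A2 | alternative 1 | (R)-1-{(2R,3R)-3-hydroxy-2-[1-(4,4,5,5-tetramethyl-1,3,2-dioxaborolan-2-yl)vinyl]-2,3-dihydrobenzofuran-5-yl}ethyl (R)-2-methylbutanoate | C=C(B1OC(C)(C)C(C)(C)O1)[C@H]1Oc2ccc([C@@H](C)OC(=O)[C@H](C)CC)cc2[C@H]1O
A3 | alternative 2 | (3R,4R)-4-[(6-acetylpyridazin-3-yl)oxy]-5-[(tert-butyldimethylsilyloxy)methyl]hex-5-en-1-yn-3-yl 3-methylbutanoate | C=C(CO[Si](C)(C)C(C)(C)C)[C@@H](Oc1ccc(C(C)=O)nn1)[C@H](OC(=O)CC(C)C)C#C
A4 | alternative 2 | (2R,3R)-5-acetyl-2-[3-(tert-butyldimethylsilyloxy)prop-1-en-2-yl]-2,3-dihydrobenzofuran-3-yl 3-methylbutanoate | C=C(CO[Si](C)(C)C(C)(C)C)[C@H]1Oc2ccc(C(C)=O)cc2[C@H]1OC(=O)CC(C)C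
A5 | alternative 3 | (1R,2R)-1-(5-acetyl-2-fluorophenyl)-3-methylbut-3-ene-1,2-diol | C=C(C)[C@@H](O)[C@H](O)c1cc(C(C)=O)ccc1F
A6 | alternative 3 | 1-[(2R,3R)-3-hydroxy-2-(prop-1-en-2-yl)-2,3-dihydrobenzofuran-5-yl]ethan-1-one | C=C(C)[C@H]1Oc2ccc(C(C)=O)cc2[C@H]1O
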